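## Structural features

Yunnaneic acid C is a bicyclo[2.2.2]oct-5-ene-2,3-dione. Bridgeheads C1 and C4 are joined by the diketone bridge C2–C3, the alkene bridge C5=C6 and the saturated bridge C7–C8. C6 carries an (E)-propenoate arm esterified with the secondary hydroxyl of (R)-3-(3,4-dihydroxyphenyl)lactic acid, C7 a free carboxyl and C8 a second catechol ring. C1, C7, C8 and C4 are four contiguous stereocentres (1R,4R,7R,8S in this core numbering). The C7 carboxyl and C8 aryl are trans, the carboxyl on the side of the dione bridge and the aryl on the side of C5=C6. The fifth, (R) centre lies far away in the lactate.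

The fragile groups are:
- the strained, non-enolisable 1,2-dione (hydration, cleavage by base or peroxide, light sensitivity as a β,γ-unsaturated ketone);
- two air-sensitive catechols;
- the acyloxy ester link, which rules out basic hydrolysis late in the route;
- the conjugated diene ester, which rules out hydrogenolysis.

The real difficulty is to place two different substituents on the C7–C8 bridge correctly relative to two different neighbouring bridges, in one absolute sense. The dione/diacid/tetraphenol pattern must then be reached without a step that another group cannot bear.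

The key step exploits the fact that C2 and C3 are bonded only to the bridgeheads. C1 and C4 are the ends of the four-carbon unit C1–C6–C5–C4 inside the ring C1–C6–C5–C4–C8–C7. The dione can therefore be added last, as a masked cis-enediol, across a cyclohexa-1,3-diene that already holds C7 and C8.

## Logic of the disconnections

**18 to 17.** The five O–CH2Ph bonds (four aryl ethers, one ester) are cut. Free catechols and the lactate acid cannot pass through hydride, ylide and oxidation chemistry, and one group type allows one final operation. The demand is a debenzylation that spares C=C bonds, the dione and the ester, so hydrogenolysis is excluded and a Lewis acid with a cation scavenger is used.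

**17 to 16 to 15.** No skeletal bond is cut. The C7 carboxyl is traced back through the aldehyde to CH2OH and the two ketones to the cis-diol. This leaves 15 with alcohols only, which tolerate the olefination that precedes it. The forward steps must oxidise an eclipsed cis-diol without C–C cleavage, and then an aldehyde without attacking the dione.

**15 to 11 and 14.** The Cα=Cβ bond of the arm is cut. This joins two fragments of similar size and brings in the lactate stereocentre ready-made. The olefination must be E-selective and neutral, and 11 must carry only one aldehyde.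

**14 to 13 to 12.** The ylide ester C–O bond and three O–benzyl bonds are cut. The stereocentre comes from the chiral pool, so the forward steps only have to avoid base strong enough to epimerise an α-acyloxy ester.

**11 to 10 to 9.** Functional-group changes only: the enal goes back to the allylic alcohol and then to the methyl ester, and the diol and C7 CH2OH go back to the carbonate and an ester. One hydride step then unmasks three groups. The price is a chemoselective oxidation of one hydroxyl out of four, next to a diol that must not be cleaved.

**9 to 7 and 8.** C1–C2 and C3–C4 are cut. This removes the bicycle, four stereocentres and the dione oxidation level in one stroke and leaves a monocyclic diene with only C7 and C8 stereogenic. The cycloaddition must occur on the face of 7 anti to the C8 aryl group.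

**7 to 4 and 5 (through 6).** C1–C7 and C4–C8 are cut, with CO2 re-inserted between C1 and C4. The pyrone places its ester carbon on C6 and, by polarity, the aryl carbon para to it, and the E-alkene gives the 7,8-trans relationship. The cycloaddition itself gives no absolute control. The enantiopure acyl group in 4 therefore serves as O-protection and as the handle that turns the two ring enantiomers into separable diastereomers.

**4 to 3 to 2 to 1.** Only C–O bonds are cut. 1 supplies the whole aryl–C3 unit with the E geometry, so the forward steps are protection, reduction and acylation.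

## Other disconnections considered

**Alternative 1:** The cut is C4–C5. In the monocyclic keto-ketal A2, base would form the only possible enolate of the C3 ketone (towards C4, since C2 is a ketal carbon). This adds to the β-carbon C5 of the methoxyacrolein arm and expels methoxide, giving A1.
- In favour: the dione is already at the right oxidation level (one carbonyl free, one as ketal). C6 arrives as the aldehyde and C7 at the acid level. After the key step A1 needs no hydride, no selective alcohol oxidation and no diol oxidation. On step economy after the key step, and in avoiding the redox risks of steps 7, 11 and 12, it is better than the chosen plan.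
- Mechanism: the tether can close only one way, so there is no facial question at the ring closure. On this point it is at least the equal of the chosen plan.
- Against: the whole stereochemical problem is moved into A2, which carries three contiguous stereocentres, a ketal beside a ketone and a labile β-methoxy enal. C1–H (vinylogous to the aldehyde) and C7–H (α to the ester) can epimerise under the base the closure needs. The arm must also reach across the ring through a boat.
- Overall: the chosen plan makes ring, bridge and four stereocentres from flat pieces in two cycloadditions, and A2 has no comparably short access.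

**Alternative 2:** The cut is C1–C7. Pd(PPh3)4 (zerovalent palladium) would ionise the allylic carbonate of A4 with inversion. The tethered malonate anion would attack the far allyl terminus C1 anti to the metal, giving A3 with net retention (Tsuji–Trost alkylation).
- In favour: the step is stereospecific and catalytic and runs near room temperature. Regiochemistry is fixed by ring size, since attack at C5 would give a four-membered ring. The acetonide survives hydride and oxidants, so the diol-versus-oxidant problem of step 7 does not arise. On conditions and on diol protection it is better than the chosen plan.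
- Against: A4 must already hold C2, C3, C4, C5 and the exocyclic benzylic C8 in defined form, and an acyclic benzylic centre is hard to set. C7 arrives as a geminal diester, so a hot dealkoxycarbonylation (Krapcho conditions) is needed and C7 is set only by protonation. The C6 CH2OSi group still has to be unmasked and oxidised. The closure forms a quaternary centre across a boat and competes with elimination of the allyl complex to a diene.
- Overall: mechanistically cleaner at the key step, structurally more demanding before it, and clearly longer.

**Alternative 3:** The cut is C1–C2. The C2 enolate of the cis-fused furanone A6 would add to C1 of the enoate while the C5–O bond leaves (an intramolecular SN2′ or [2,3]-type shift), giving the acyloin A5.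
- In favour: C2 is delivered to the face from which the oxygen departs, so C1 and C4 follow from the cis ring fusion without steric competition. This is better than the sterically governed approach of step 5. Only one secondary alcohol must be oxidised to reach the dione, and C7 is already at the acid level.
- Against: the ketone of A6 has a second α-position, the ring-fusion carbon C4. Its enolate can expel the same C5–O bond by β-elimination and open a path to aromatisation. The two methyl esters on C6 and C7 are not differentiated, although one must be reduced and the other kept. A6 itself needs four stereocentres in a strained bicycle.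
- Overall: shorter after the key step, longer and less certain before it.

Key step: step 5

Assumption: core atoms keep the numbering C1–C8 of bicyclo[2.2.2]oct-5-ene-2,3-dione in all intermediates, and commercial 12 is used as the free acid (its sodium salt behaves the same in step 8).

## Steps

Step 1
Reactants: 1 caffeic acid, (E)-3-(3,4-dihydroxyphenyl)prop-2-enoic acid
Product: 2 benzyl (E)-3-[3,4-bis(benzyloxy)phenyl]prop-2-enoate
Conditions: BnBr (3.3 equiv), K2CO3, DMF, 60 °C
Reagents that add atoms: benzyl bromide, BrCc1ccccc1
Why: Williamson alkylation of the two phenoxides and of the carboxylate; benzyl is chosen because it survives 160 °C, hydride and the oxidations and can be removed at the end without hydrogen.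

Step 2
Reactants: 2 benzyl (E)-3-[3,4-bis(benzyloxy)phenyl]prop-2-enoate
Product: 3 (E)-3-[3,4-bis(benzyloxy)phenyl]prop-2-en-1-ol
Conditions: iBu2AlH (2.5 equiv), CH2Cl2, −78 → 0 °C; aq. potassium sodium tartrate (KNaC4H4O6)
Reagents that add atoms: none
Why: 1,2-Reduction of the conjugated ester by diisobutylaluminium hydride gives the allylic alcohol without touching the C=C bond, so the E geometry is kept.

Step 3
Reactants: 3 (E)-3-[3,4-bis(benzyloxy)phenyl]prop-2-en-1-ol
Product: 4 (E)-3-[3,4-bis(benzyloxy)phenyl]prop-2-enyl (1S,4R)-4,7,7-trimethyl-3-oxo-2-oxabicyclo[2.2.1]heptane-1-carboxylate, the (1S,4R)-camphanate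
Conditions: (1S)-camphanic chloride, Et3N, DMAP (cat.), CH2Cl2, 0 °C → rt
Reagents that add atoms: (1S,4R)-camphanic chloride, O=C(Cl)[C@@]12CC[C@@](C)(C(=O)O1)C2(C)C
Why: Acylation of the primary alcohol by nucleophilic acyl substitution; the ester is slim next to the future C7, is cleaved later by the same hydride that reduces the C6 ester, and its fixed, non-epimerisable chirality makes the two ring enantiomers of the next step diastereomers.

Step 4
Reactants: 4 (E)-3-[3,4-bis(benzyloxy)phenyl]prop-2-enyl (1S,4R)-camphanate; 5 methyl coumalate (methyl 2-oxo-2H-pyran-5-carboxylate)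
Product: 7 methyl (3S,4S)-4-[3,4-bis(benzyloxy)phenyl]-3-{[(1S,4R)-camphanoyloxy]methyl}cyclohexa-1,5-diene-1-carboxylate (3,4-trans), via bridged lactone 6 (not isolated)
Conditions: 5 (2 equiv), BHT (cat.), toluene, 130 °C, sealed tube; then separation of the two diastereomers by crystallisation or chromatography
Reagents that add atoms: none
Why: Inverse-electron-demand Diels–Alder reaction of the electron-poor 2-pyrone: the nucleophilic styrene carbon (remote from the aryl ring) bonds to C6 of the pyrone, which puts the aryl carbon para to the ester carbon, and suprafacial addition to the E-alkene fixes the 3,4-trans relationship; lactone 6 then loses CO2 by retro-[4+2] under the same conditions. The remote camphanoyl group should not bias the alkene face, so both ring enantiomers form as diastereomers and the (3S,4S) isomer 7 is separated, its assignment to be secured by crystallography of 7 or 9.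

Step 5
Reactants: 7 methyl (3S,4S)-4-[3,4-bis(benzyloxy)phenyl]-3-{[(1S,4R)-camphanoyloxy]methyl}cyclohexa-1,5-diene-1-carboxylate; 8 vinylene carbonate (1,3-dioxol-2-one)
Product: 9 cyclic carbonate of methyl 8-[3,4-bis(benzyloxy)phenyl]-7-{[(1S,4R)-camphanoyloxy]methyl}-2,3-cis-dihydroxybicyclo[2.2.2]oct-5-ene-6-carboxylate (aryl syn to C5=C6; C7 substituent syn to the C2–C3 bridge; carbonate syn to C5=C6)
Conditions: 8 (neat, 15 equiv), BHT (cat.), Ar, sealed tube, 150–160 °C
Reagents that add atoms: none
Why: A concerted, thermally allowed [4+2] cycloaddition, suprafacial on both partners; the closest known reaction type is the addition of vinylene carbonate to cyclohexa-1,3-dienes on the way to bicyclo[2.2.2]octene-2,3-diols and their diones. The only ring closed, C1–C2–C3–C4–C5–C6, forms intermolecularly by bonding the two dienophile carbons to the diene termini C1 and C4 in one event, and C7–C8 becomes the third bridge. C2 and C3 are cis because the cis-dienophile adds suprafacially; the endo mode (carbonate under C5=C6, away from the C7 substituent) is expected, but either orientation serves because both carbinols later become carbonyls. C1 and C4 are set by the choice of π-face: addition anti to the C8 aryl gives the required configuration and leaves the aryl syn to C5=C6 and the C7 group syn to the new bridge. Facial selectivity is the only selectivity needed, since the dienophile is symmetric. In the boat-like transition state the group on the attacked face meets the exo hydrogen of the dienophile in a 1,3-diaxial-type contact, which costs more for the ring-attached aryl at C8 than for the CH2 group at C7, whose acyloxy tail can turn away; this is why a slim ester is used there in place of a bulky silyl ether. Vinylene carbonate is only weakly polarised and the ester makes the diene mildly electron-poor, so the reaction is of near-neutral demand and needs heat and a large excess of dienophile, which also dilutes 7 against self-dimerisation. The wrong-face adduct is a diastereomer and can be removed.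

Step 6
Reactants: 9 cyclic carbonate adduct
Product: 10 8-[3,4-bis(benzyloxy)phenyl]-6,7-bis(hydroxymethyl)bicyclo[2.2.2]oct-5-ene-2,3-cis-diol (diol syn to C5=C6; C7 and C8 as in 9)
Conditions: iBu2AlH (12 equiv), CH2Cl2, −78 → 23 °C; aq. KNaC4H4O6
Reagents that add atoms: none
Why: Hydride reduction turns the conjugated methyl ester into the allylic alcohol (1,2-addition) and cleaves the cyclic carbonate and the camphanoyl ester reductively in the same operation; no stereocentre is involved.

Step 7
Reactants: 10 tetraol
Product: 11 8-[3,4-bis(benzyloxy)phenyl]-2,3-cis-dihydroxy-7-(hydroxymethyl)bicyclo[2.2.2]oct-5-ene-6-carbaldehyde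
Conditions: CuCl (10 mol%), TEMPO (10 mol%), O2 (1 atm), DMF, rt
Reagents that add atoms: none
Why: The aerobic copper/nitroxyl oxidation converts allylic primary alcohols much faster than unactivated primary or secondary ones and has no pathway for glycol cleavage; MnO2, the usual reagent for allylic alcohols, is avoided because it can split 1,2-diols.

Step 8
Reactants: 12 (R)-danshensu, (R)-3-(3,4-dihydroxyphenyl)-2-hydroxypropanoic acid
Product: 13 benzyl (R)-3-[3,4-bis(benzyloxy)phenyl]-2-hydroxypropanoate
Conditions: BnBr (3.1 equiv), K2CO3, DMF, rt
Reagents that add atoms: benzyl bromide, BrCc1ccccc1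
Why: Carbonate base ionises only the two phenols and the carboxylic acid, which are benzylated (Williamson alkylation), while the secondary hydroxyl stays free; the stereocentre is not touched.

Step 9
Reactants: 13 benzyl (R)-3-[3,4-bis(benzyloxy)phenyl]-2-hydroxypropanoate
Product: 14 benzyl (R)-3-[3,4-bis(benzyloxy)phenyl]-2-{[(triphenylphosphoranylidene)acetyl]oxy}propanoate
Conditions: Ph3P=C=C=O (1.0 equiv), THF, 65 °C
Reagents that add atoms: (triphenylphosphoranylidene)ketene, O=C=C=P(c1ccccc1)(c1ccccc1)c1ccccc1
Why: Addition of the O–H bond across the cumulated ylide gives the ester-stabilised phosphorane directly; no base is present, so the α-acyloxy stereocentre is not at risk.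

Step 10
Reactants: 11 enal triol; 14 phosphorane
Product: 15 benzyl (R)-3-[3,4-bis(benzyloxy)phenyl]-2-({(E)-3-[8-[3,4-bis(benzyloxy)phenyl]-2,3-cis-dihydroxy-7-(hydroxymethyl)bicyclo[2.2.2]oct-5-en-6-yl]prop-2-enoyl}oxy)propanoate
Conditions: CH2Cl2, rt → 40 °C
Reagents that add atoms: none
Why: Wittig olefination with an ester-stabilised ylide is E-selective, runs under neutral conditions and tolerates the three free hydroxyls; it attaches the complete lactate ester in one convergent step.

Step 11
Reactants: 15 dienoate triol
Product: 16 benzyl (R)-3-[3,4-bis(benzyloxy)phenyl]-2-({(E)-3-[8-[3,4-bis(benzyloxy)phenyl]-7-formyl-2,3-dioxobicyclo[2.2.2]oct-5-en-6-yl]prop-2-enoyl}oxy)propanoate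
Conditions: DMSO (12 equiv), (CF3CO)2O (9 equiv), CH2Cl2, −78 °C; then iPr2NEt, −78 → −20 °C; light excluded
Reagents that add atoms: none
Why: Swern oxidation with activated dimethyl sulfoxide is the established way to turn bicyclo[2.2.2]octene-2,3-cis-diols into the 1,2-diones without C–C cleavage, and it oxidises the primary alcohol to the aldehyde in the same pot. The bridgeheads cannot enolise, and the only epimerisable centre, C7, can equilibrate only towards the required trans arrangement, since the cis isomer would eclipse the aryl group.

Step 12
Reactants: 16 aldehyde dione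
Product: 17 8-[3,4-bis(benzyloxy)phenyl]-6-[(E)-3-({(R)-1-(benzyloxy)-3-[3,4-bis(benzyloxy)phenyl]-1-oxopropan-2-yl}oxy)-3-oxoprop-1-enyl]-2,3-dioxobicyclo[2.2.2]oct-5-ene-7-carboxylic acid
Conditions: NaClO2, NaH2PO4, 2-methyl-2-butene (excess), tBuOH/THF/H2O, 0 °C → rt
Reagents that add atoms: sodium chlorite, [Na+].[O-]Cl=O
Why: Pinnick oxidation takes the aldehyde to the acid through the chlorite adduct, which fragments only when a formyl hydrogen is present, so the ketones and the electron-poor diene should be left alone; 2-methyl-2-butene removes hypochlorous acid before it can chlorinate the electron-rich rings.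

Step 13
Reactants: 17 penta-O-benzyl acid
Product: 18 yunnaneic acid C, (2R)-2-({(E)-3-[(1R,4R,7R,8S)-7-carboxy-8-(3,4-dihydroxyphenyl)-2,3-dioxobicyclo[2.2.2]oct-5-en-6-yl]prop-2-enoyl}oxy)-3-(3,4-dihydroxyphenyl)propanoic acid (core locants as used throughout)
Conditions: BCl3 (15 equiv), C6HMe5 (15 equiv), CH2Cl2, −78 → 0 °C; then aq. THF; light and air excluded
Reagents that add atoms: none
Why: Lewis-acid debenzylation with pentamethylbenzene as a non-basic benzyl-cation trap cleaves aryl benzyl ethers at low temperature and the benzyl ester on warming, without hydrogen, base or nucleophile, so the alkenes, the acyloxy ester and the dione should survive; the scavenger prevents C-benzylation of the liberated catechols.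

## Compound list

1 | caffeic acid | O=C(O)/C=C/c1ccc(O)c(O)c1 | starting material
2 | benzyl (E)-3-[3,4-bis(benzyloxy)phenyl]prop-2-enoate | O=C(/C=C/c1ccc(OCc2ccccc2)c(OCc2ccccc2)c1)OCc1ccccc1 | intermediate
3 | (E)-3-[3,4-bis(benzyloxy)phenyl]prop-2-en-1-ol | OC/C=C/c1ccc(OCc2ccccc2)c(OCc2ccccc2)c1 | intermediate
4 | (E)-3-[3,4-bis(benzyloxy)phenyl]prop-2-enyl (1S,4R)-camphanate | O=C(OC/C=C/c1ccc(OCc2ccccc2)c(OCc2ccccc2)c1)[C@@]12CC[C@@](C)(C(=O)O1)C2(C)C | intermediate
5 | methyl coumalate | COC(=O)C1=COC(=O)C=C1 | starting material
6 | methyl 8-[3,4-bis(benzyloxy)phenyl]-7-{[(1S,4R)-camphanoyloxy]methyl}-3-oxo-2-oxabicyclo[2.2.2]oct-5-ene-6-carboxylate (7,8-trans; drawn with the aryl syn to C5=C6, the other orientation gives the same diene) | COC(=O)C1=C[C@H]2C(=O)O[C@@H]1[C@H](COC(=O)[C@@]34CC[C@@](C)(C(=O)O3)C4(C)C)[C@H]2c1ccc(OCc2ccccc2)c(OCc2ccccc2)c1 | intermediate (not isolated)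
7 | methyl (3S,4S)-4-[3,4-bis(benzyloxy)phenyl]-3-{[(1S,4R)-camphanoyloxy]methyl}cyclohexa-1,5-diene-1-carboxylate | COC(=O)C1=C[C@H](COC(=O)[C@@]23CC[C@@](C)(C(=O)O2)C3(C)C)[C@@H](c2ccc(OCc3ccccc3)c(OCc3ccccc3)c2)C=C1 | intermediate (key-step precursor)
8 | vinylene carbonate | O=C1OC=CO1 | starting material
9 | cyclic carbonate of methyl 8-[3,4-bis(benzyloxy)phenyl]-7-{[(1S,4R)-camphanoyloxy]methyl}-2,3-cis-dihydroxybicyclo[2.2.2]oct-5-ene-6-carboxylate | COC(=O)C1=C[C@H]2[C@H]3OC(=O)O[C@H]3[C@@H]1[C@H](COC(=O)[C@@]45CC[C@@](C)(C(=O)O4)C5(C)C)[C@H]2c1ccc(OCc2ccccc2)c(OCc2ccccc2)c1 | intermediate (key-step product)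
10 | 8-[3,4-bis(benzyloxy)phenyl]-6,7-bis(hydroxymethyl)bicyclo[2.2.2]oct-5-ene-2,3-cis-diol | OCC1=C[C@H]2[C@@H](O)[C@@H](O)[C@@H]1[C@H](CO)[C@H]2c1ccc(OCc2ccccc2)c(OCc2ccccc2)c1 | intermediate
11 | 8-[3,4-bis(benzyloxy)phenyl]-2,3-cis-dihydroxy-7-(hydroxymethyl)bicyclo[2.2.2]oct-5-ene-6-carbaldehyde | O=CC1=C[C@H]2[C@@H](O)[C@@H](O)[C@@H]1[C@H](CO)[C@H]2c1ccc(OCc2ccccc2)c(OCc2ccccc2)c1 | intermediate
12 | (R)-danshensu | O[C@H](Cc1ccc(O)c(O)c1)C(=O)O | starting material
13 | benzyl (R)-3-[3,4-bis(benzyloxy)phenyl]-2-hydroxypropanoate | O[C@H](Cc1ccc(OCc2ccccc2)c(OCc2ccccc2)c1)C(=O)OCc1ccccc1 | intermediate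
14 | benzyl (R)-3-[3,4-bis(benzyloxy)phenyl]-2-{[(triphenylphosphoranylidene)acetyl]oxy}propanoate | O=C(C=P(c1ccccc1)(c1ccccc1)c1ccccc1)O[C@H](Cc1ccc(OCc2ccccc2)c(OCc2ccccc2)c1)C(=O)OCc1ccccc1 | intermediate
15 | dienoate triol (Wittig product) | O=C(/C=C/C1=C[C@H]2[C@@H](O)[C@@H](O)[C@@H]1[C@H](CO)[C@H]2c1ccc(OCc2ccccc2)c(OCc2ccccc2)c1)O[C@H](Cc1ccc(OCc2ccccc2)c(OCc2ccccc2)c1)C(=O)OCc1ccccc1 | intermediate
16 | 7-formyl-2,3-dione (penta-O-benzyl) | O=C(/C=C/C1=C[C@H]2C(=O)C(=O)[C@@H]1[C@H](C=O)[C@H]2c1ccc(OCc2ccccc2)c(OCc2ccccc2)c1)O[C@H](Cc1ccc(OCc2ccccc2)c(OCc2ccccc2)c1)C(=O)OCc1ccccc1 | intermediate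
17 | penta-O-benzyl yunnaneic acid C (C7 carboxyl free) | O=C(/C=C/C1=C[C@H]2C(=O)C(=O)[C@@H]1[C@H](C(=O)O)[C@H]2c1ccc(OCc2ccccc2)c(OCc2ccccc2)c1)O[C@H](Cc1ccc(OCc2ccccc2)c(OCc2ccccc2)c1)C(=O)OCc1ccccc1 | intermediate
18 | yunnaneic acid C | O=C(/C=C/C1=C[C@H]2C(=O)C(=O)[C@@H]1[C@H](C(=O)O)[C@H]2c1ccc(O)c(O)c1)O[C@H](Cc1ccc(O)c(O)c1)C(=O)O | target

## Step count and least certain steps

Total: 13 steps. Longest linear sequence: 11 steps (steps 1–7 and 10–13).

**Step 5 (key step).** The process most likely to fail is facial discrimination: the aryl and acyloxymethyl groups sit on opposite faces and differ only moderately in size, so wrong-face attack may compete. Slow 1,5-hydrogen shift or self-dimerisation of 7 and polymerisation of 8 during long heating are further risks. The fallback inverts the order of the two cycloadditions and sets out from 5 and 8. Heated together (neat, about 150 °C), they should give, after loss of CO2, racemic methyl cis-2-oxo-3a,7a-dihydro-1,3-benzodioxole-5-carboxylate F1. A second Diels–Alder reaction of F1 with 4 (toluene, 130–150 °C) then forms C1–C7 and C4–C8 and comes back to the route at 9. In that mode both carbonate oxygens block one face of the diene, so the alkene must add anti to them. Polarity sends its nucleophilic carbon to C1. The remaining question, aryl endo versus exo, is governed by a different element than in step 5. The camphanoyl group again makes the ring enantiomers separable as diastereomers at 9.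

**Step 4.** Two processes may fail: a sluggish cycloaddition of the 1,2-disubstituted styrene with competing decomposition of 5, and co-crystallisation or co-elution of the two diastereomers. If the cycloaddition itself fails, the inverted order through F1 bypasses 7. If only the separation fails, the fallback sets out from 3. Acetylation (Ac2O, pyridine) gives (E)-3-[3,4-bis(benzyloxy)phenyl]prop-2-enyl acetate F2. The same thermal reaction with 5 gives the racemic trans diene acetate, and the enantiomers are separated by preparative chromatography on a chiral stationary phase to provide methyl (3S,4S)-3-(acetoxymethyl)-4-[3,4-bis(benzyloxy)phenyl]cyclohexa-1,5-diene-1-carboxylate F3. Cycloaddition with 8 as in step 5 gives the acetate analogue of the carbonate adduct F4, and diisobutylaluminium hydride reduction returns to the route at 10.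

**Step 7.** Over-oxidation at the C7 hydroxymethyl group, or inhibition of the copper catalyst by the chelating cis-diol, may leave mixtures. The fallback sets out from 10 and masks the diol. 2,2-Dimethoxypropane with PPTS gives the 2,3-O-isopropylidene derivative of the tetraol F5. With no free glycol present, MnO2 in CH2Cl2 can now be used safely and gives the acetonide enal F6. Wittig reaction with 14 gives the acetonide of the dienoate F7, and aqueous acetic acid at 40 °C removes the ketal and comes back at 15.

**Step 11 (and with it step 12).** The threefold oxidation may stop at the α-ketol, form methylthiomethyl ethers or cleave the eclipsed diol. In step 12 the strained dione may be attacked by chlorite. The fallback sets out from 15 and changes the order. Catalytic TEMPO with catalytic NaOCl and stoichiometric NaClO2 (MeCN, phosphate buffer) oxidises only the primary alcohol and gives the 2,3-diol 7-carboxylic acid F8. 2-Iodoxybenzoic acid in DMSO, which tolerates free acids and oxidises 1,2-diols to 1,2-diones without cleavage, then returns to the route at 17.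

## Further compounds

F1 | step 5 | methyl cis-2-oxo-3a,7a-dihydro-1,3-benzodioxole-5-carboxylate (racemic; the enantiomer drawn leads to 9) | COC(=O)C1=C[C@@H]2OC(=O)O[C@@H]2C=C1
F2 | step 4 | (E)-3-[3,4-bis(benzyloxy)phenyl]prop-2-enyl acetate | CC(=O)OC/C=C/c1ccc(OCc2ccccc2)c(OCc2ccccc2)c1
F3 | step 4 | methyl (3S,4S)-3-(acetoxymethyl)-4-[3,4-bis(benzyloxy)phenyl]cyclohexa-1,5-diene-1-carboxylate | COC(=O)C1=C[C@H](COC(C)=O)[C@@H](c2ccc(OCc3ccccc3)c(OCc3ccccc3)c2)C=C1
F4 | step 4 | cyclic carbonate of methyl 7-(acetoxymethyl)-8-[3,4-bis(benzyloxy)phenyl]-2,3-cis-dihydroxybicyclo[2.2.2]oct-5-ene-6-carboxylate | COC(=O)C1=C[C@H]2[C@H]3OC(=O)O[C@H]3[C@@H]1[C@H](COC(C)=O)[C@H]2c1ccc(OCc2ccccc2)c(OCc2ccccc2)c1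
F5 | step 7 | 2,3-O-isopropylidene derivative of 10 | OCC1=C[C@H]2[C@H]3OC(C)(C)O[C@H]3[C@@H]1[C@H](CO)[C@H]2c1ccc(OCc2ccccc2)c(OCc2ccccc2)c1
F6 | step 7 | 2,3-O-isopropylidene derivative of 11 | O=CC1=C[C@H]2[C@H]3OC(C)(C)O[C@H]3[C@@H]1[C@H](CO)[C@H]2c1ccc(OCc2ccccc2)c(OCc2ccccc2)c1
F7 | step 7 | 2,3-O-isopropylidene derivative of 15 | O=C(/C=C/C1=C[C@H]2[C@H]3OC(C)(C)O[C@H]3[C@@H]1[C@H](CO)[C@H]2c1ccc(OCc2ccccc2)c(OCc2ccccc2)c1)O[C@H](Cc1ccc(OCc2ccccc2)c(OCc2ccccc2)c1)C(=O)OCc1ccccc1
F8 | step 11 | 2,3-cis-diol 7-carboxylic acid corresponding to 15 | O=C(/C=C/C1=C[C@H]2[C@@H](O)[C@@H](O)[C@@H]1[C@H](C(=O)O)[C@H]2c1ccc(OCc2ccccc2)c(OCc2ccccc2)c1)O[C@H](Cc1ccc(OCc2ccccc2)c(OCc2ccccc2)c1)C(=O)OCc1ccccc1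
A1 | alternative 1 | tert-butyl 8-(3,4-dimethoxyphenyl)-6-formyl-2,2-dimethoxy-3-oxobicyclo[2.2.2]oct-5-ene-7-carboxylate | O=CC1=C[C@H]2C(=O)C(OC)(OC)[C@@H]1[C@H](C(=O)OC(C)(C)C)[C@H]2c1ccc(OC)c(OC)c1
A2 | alternative 1 | tert-butyl 2-(3,4-dimethoxyphenyl)-6-(1-formyl-2-methoxyvinyl)-5,5-dimethoxy-4-oxocyclohexane-1-carboxylate (all-trans at the three ring stereocentres; either alkene geometry) | COC=C(C=O)[C@@H]1C(OC)(OC)C(=O)C[C@H](c2ccc(OC)c(OC)c2)[C@H]1C(=O)OC(C)(C)C
A3 | alternative 2 | dimethyl 6-[(tert-butyldimethylsilyloxy)methyl]-8-(3,4-dimethoxyphenyl)-2,3-(isopropylidenedioxy)bicyclo[2.2.2]oct-5-ene-7,7-dicarboxylate | CC(C)(C)[Si](C)(C)OCC1=C[C@H]2[C@H]3OC(C)(C)O[C@H]3[C@@H]1C(C(=O)OC)(C(=O)OC)[C@H]2c1ccc(OC)c(OC)c1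
A4 | alternative 2 | dimethyl 2-[(3,4-dimethoxyphenyl){6-[(tert-butyldimethylsilyloxy)methyl]-5-(methoxycarbonyloxy)-2,2-dimethyl-3a,4,5,7a-tetrahydro-1,3-benzodioxol-4-yl}methyl]malonate (carbonate cis to the side chain) | COC(=O)O[C@H]1C(CO[Si](C)(C)C(C)(C)C)=C[C@@H]2OC(C)(C)O[C@@H]2[C@H]1[C@H](c1ccc(OC)c(OC)c1)C(C(=O)OC)C(=O)OC
A5 | alternative 3 | dimethyl 8-(3,4-dimethoxyphenyl)-2-hydroxy-3-oxobicyclo[2.2.2]oct-5-ene-6,7-dicarboxylate | COC(=O)C1=C[C@H]2C(=O)[C@@H](O)[C@@H]1[C@H](C(=O)OC)[C@H]2c1ccc(OC)c(OC)c1
A6 | alternative 3 | dimethyl 4-(3,4-dimethoxyphenyl)-3-oxo-2,3,3a,4,5,7a-hexahydro-1-benzofuran-5,7-dicarboxylate (cis ring fusion, 4,5-trans) | COC(=O)C1=C[C@H](C(=O)OC)[C@@H](c2ccc(OC)c(OC)c2)[C@@H]2C(=O)CO[C@H]12
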